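The ten-membered carbocycle C1–C10, with methyls on C4 and C10 and the three-carbon unit C11–C13 on C7, is a farnesyl chain folded head to tail, so the route rests on disconnecting the ring bond C6–C7. A (+)-germacrene A synthase forms this bond in native (2E,6E)-farnesyl diphosphate, an acyclic, achiral precursor made from farnesol, and thereby delivers the whole carbon skeleton, the ring and C7 in the configuration of the target in one operation. The two ring olefins and the isopropenyl group are the handles for the rest: known P450 enzymes build the lactone, the 4,5-epoxide and the C9 carbinol, and short chemistry sets C8, C10 and C4 and attaches the two esters.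

Key step: step 3

Remarks on the chemistry
- Germacrane numbering and the usual germacranolide projection are used (H6 β, H7 α; C12 is the lactone carbonyl).
- (R)-Germacrene A carries the C7 configuration the target needs (H7 α; the descriptor becomes 7S in the lactones only because priorities change), so the natural (+)-selective synthase and the unmodified diphosphate are used.
- 4 is drawn as the free acid and handled as its ammonium salt. In the P450 steps NADPH is catalytic and is recycled with phosphite dehydrogenase and sodium phosphite.
- The 9β configuration drawn for 13 is an assumption without consequence, because C9 becomes a ketone in step 7.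
- The ring-cis geometry drawn for the enol derivatives 15, 16 and 24 is the expected one and is not critical.

Step 1
Reactants: 1 (2E,6E)-farnesol
Product: 3 (2E,6E)-farnesyl chloride, via farnesyl mesylate 2 (not isolated)
Conditions: MsCl, 2,4,6-collidine, LiCl, DMF, 0 °C
Reagents that add atoms: lithium chloride, [Li+].[Cl-]
Why: The primary allylic mesylate formed in situ should be displaced by chloride in a direct SN2 reaction at 0 °C, conditions under which farnesyl systems keep the 2E geometry and do not undergo allylic transposition.

Step 2
Reactants: 3 (2E,6E)-farnesyl chloride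
Product: 4 (2E,6E)-farnesyl diphosphate
Conditions: (Bu4N)3HP2O7, MeCN, rt; Dowex 50W (NH4+ form); cellulose, iPrOH/NH4OH/H2O
Reagents that add atoms: tris(tetrabutylammonium) hydrogen diphosphate, CCCC[N+](CCCC)(CCCC)CCCC.CCCC[N+](CCCC)(CCCC)CCCC.CCCC[N+](CCCC)(CCCC)CCCC.OP(=O)([O-])OP(=O)([O-])[O-]
Why: SN2 displacement of a primary allylic chloride by the diphosphate anion in acetonitrile is the standard preparation of allylic diphosphates and should give 4 without 1,3-transposition, in the salt form the enzyme accepts.

Step 3
Reactants: 4 (2E,6E)-farnesyl diphosphate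
Product: 6 (+)-(R)-germacrene A, via germacradienyl cation 5 (not isolated)
Conditions: recombinant (+)-germacrene A synthase (chicory or lettuce enzyme from E. coli), MgCl2, HEPES pH 7.5, DTT, 25 °C, pentane overlay; cold neutral work-up, no silica, no heating
Reagents that add atoms: none
Why: Mg2+-assisted ionisation of the allylic diphosphate gives the (E,E)-farnesyl cation, the C10=C11 π bond of the same chain attacks C1 (target C6) to form the C6–C7 bond and the tertiary C11 cation 5, and loss of a proton from a methyl group on C11 gives the isopropenyl group of 6. This is the native reaction of a class I terpene synthase, the closest known type being the enzymatic 1,10 cation–olefin cyclisation of farnesyl diphosphate. The ten-membered ring closes in the 10-exo mode with respect to the C10=C11 olefin (bond to its less substituted carbon, charge on tertiary C11), the eleven-membered alternative being excluded by the fold of the active site. The only new stereocentre, C7 (R in 6, the carbon that carries H7 α in the target), is set by the enzyme, which presents one face of the C10=C11 olefin to C1. The step needs 1,10- over 1,11- and 1,6-closure, retention of both E olefins and release of the neutral triene without reprotonation: the 2E geometry of 4 keeps C1 away from C6=C7, the trisubstituted C10=C11 olefin directs the charge to C11, and the two-phase, neutral, cool work-up prevents Cope rearrangement to β-elemene and acid-induced cyclisation to selinenes.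

Step 4
Reactants: 6 (+)-(R)-germacrene A
Product: 11 (+)-costunolide, via germacrene A alcohol 7 (not isolated), via germacrene A aldehyde 8 (not isolated), via germacrene A acid 9 (not isolated), via 6α-hydroxy acid 10 (not isolated)
Conditions: yeast microsomes with germacrene A oxidase (CYP71AV type), costunolide synthase (CYP71BL2) and CPR; NADPH (cat.), phosphite dehydrogenase, Na2HPO3; air, Tris pH 7.5, 30 °C, no thiols
Reagents that add atoms: dioxygen, O=O
Why: These are the native cytochrome P450 oxidations of the pathway, in which the oxidase should hydroxylate the allylic C12 methyl three times to the acrylic acid, the synthase should hydroxylate the allylic C6 methylene on the α face under enzyme control, and the 6α-hydroxy acid should close spontaneously to the trans-fused γ-lactone.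

Step 5
Reactants: 11 (+)-costunolide
Product: 12 (–)-parthenolide
Conditions: yeast microsomes with parthenolide synthase (CYP71CA1) and CPR; NADPH (cat.), phosphite dehydrogenase, Na2HPO3; air, Tris pH 7.5, 30 °C
Reagents that add atoms: dioxygen, O=O
Why: The native P450 epoxidation of costunolide should oxidise only the C4=C5 olefin from its outer face to the 4α,5β-epoxide (4R,5R), a site selectivity that peracids, which prefer C1=C10, do not give, and it sets the C5–O bond as in the target.

Step 6
Reactants: 12 (–)-parthenolide
Product: 13 9β-hydroxyparthenolide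
Conditions: engineered P450 BM3 (CYP102A1) variant selective for C9; NADPH (cat.), phosphite dehydrogenase, Na2HPO3; air, KPi pH 8.0, rt
Reagents that add atoms: dioxygen, O=O
Why: Laboratory-evolved variants of this self-sufficient bacterial P450 are known to hydroxylate the allylic C9 methylene of parthenolide by hydrogen abstraction and oxygen rebound with high site selectivity, which no chemical allylic oxidant offers on this ring.

Step 7
Reactants: 13 9β-hydroxyparthenolide
Product: 14 9-oxoparthenolide
Conditions: Dess–Martin periodinane, NaHCO3, CH2Cl2, 0 °C to rt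
Reagents that add atoms: none
Why: Dess–Martin oxidation of a secondary allylic alcohol under buffered conditions should give the enone without touching the epoxide or the methylene lactone, and conjugation to C9=O removes the nucleophilicity of C1=C10 that otherwise opens the epoxide across the ring.

Step 8
Reactants: 14 9-oxoparthenolide
Product: 16 9-(trimethylsilyloxy)-8,9-didehydroparthenolide, via lithium dienolate 15 (not isolated)
Conditions: LiHMDS, TMSCl (premixed), THF, –78 °C; pentane, filtration
Reagents that add atoms: chlorotrimethylsilane, C[Si](C)(C)Cl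
Why: Kinetic deprotonation of an enone by a hindered amide occurs at the α′ position, here C8 as the only saturated α carbon, and in situ O-silylation should give the cross-conjugated 2-silyloxy diene while the low temperature and the bulk of the base spare the methylene lactone and the epoxide.

Step 9
Reactants: 16 9-(trimethylsilyloxy)-8,9-didehydroparthenolide
Product: 19 8α-hydroxy-9-oxoparthenolide, via silyloxy epoxide 17 (not isolated), via 8α-silyloxy ketone 18 (not isolated)
Conditions: mCPBA, NaHCO3, CH2Cl2, –20 °C; then TBAF, AcOH, THF, 0 °C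
Reagents that add atoms: 3-chloroperoxybenzoic acid, OOC(=O)c1cccc(Cl)c1
Why: In this Rubottom oxidation the peracid should attack only the electron-rich enol ether double bond, the silyloxy oxirane should open with 1,4-silyl shift to the α-silyloxy ketone, and C8 should become 8α (R) because allylic 1,3-strain holds H7 in the plane of the enol ether so that the reagent approaches the face turned away from the macrocycle, which is the face syn to H7.

Step 10
Reactants: 19 8α-hydroxy-9-oxoparthenolide; 20 angelic acid
Product: 22 8α-angeloyloxy-9-oxoparthenolide, via mixed anhydride 21 (not isolated)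
Conditions: 20, 2,4,6-Cl3C6H2COCl, Et3N, PhMe, rt, filter; then 19, PhMe, 80 °C
Reagents that add atoms: none
Why: Yamaguchi esterification through the angelic 2,4,6-trichlorobenzoic mixed anhydride, run hot without a nucleophilic catalyst, is the established way to acylate hindered secondary alcohols with angelic acid without Z-to-E isomerisation to the tiglate, and it leaves the C8 configuration untouched.

Step 11
Reactants: 22 8α-angeloyloxy-9-oxoparthenolide
Product: 23 13-dimethylamino-11βH-11,13-dihydro-8α-angeloyloxy-9-oxoparthenolide
Conditions: Me2NH (2 M in THF), THF, 0 °C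
Reagents that add atoms: dimethylamine, CNC
Why: Aza-Michael addition of a secondary amine to the unhindered exocyclic methylene lactone is much faster than addition to the α-methyl, β-substituted ring enone or to the angelate and masks the acrylate for step 12, protonation of the lactone enolate from the less hindered face giving the 11βH adduct whose new centre is removed again in step 15.

Step 12
Reactants: 23 13-dimethylamino-11βH-11,13-dihydro-8α-angeloyloxy-9-oxoparthenolide
Product: 25 8α-angeloyloxy-13-dimethylamino-4α,5β-epoxy-9-oxo-10αH,11βH-germacran-12,6α-olide, via copper enolate 24 (not isolated)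
Conditions: [(Ph3P)CuH]6, H2O (few equiv), degassed THF/PhMe, rt
Reagents that add atoms: none
Why: Conjugate reduction with Stryker's reagent should deliver hydride to C1 of the ketone enone only, the trisubstituted angelate and the epoxide being inert to it at room temperature, and protonation of the copper enolate at C10 from the periphery of the ring, the face that reagents take on C1=C10 of the parent lactones, should give the 10αH, 10β-methyl (10R) ketone.

Step 13
Reactants: 25 8α-angeloyloxy-13-dimethylamino-4α,5β-epoxy-9-oxo-10αH,11βH-germacran-12,6α-olide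
Product: 26 8α-angeloyloxy-13-dimethylamino-4β,5β-dihydroxy-9-oxo-10αH,11βH-germacran-12,6α-olide
Conditions: HClO4 (aq), THF/H2O, 0 °C to rt; then NaHCO3
Reagents that add atoms: water, O
Why: Acid-catalysed hydrolysis of a trisubstituted epoxide proceeds by attack of water on the tertiary carbon anti to the leaving oxygen, so C4 should be inverted to 4β-OH (4S) while the C5–O bond (5R) is untouched, and with C1=C10 saturated and the C8 and C10 hydrogens deactivated by the carbonyl group no transannular partner is left.

Step 14
Reactants: 26 8α-angeloyloxy-13-dimethylamino-4β,5β-dihydroxy-9-oxo-10αH,11βH-germacran-12,6α-olide; 27 isobutyryl chloride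
Product: 28 8α-angeloyloxy-13-dimethylamino-4β-hydroxy-5β-isobutyryloxy-9-oxo-10αH,11βH-germacran-12,6α-olide
Conditions: 27, pyridine, DMAP (cat.), CH2Cl2, 0 °C
Reagents that add atoms: none
Why: Acylation with an acid chloride should take place only at the secondary C5 hydroxyl, because a tertiary alcohol such as C4–OH is not acylated under these conditions.

Step 15
Reactants: 28 8α-angeloyloxy-13-dimethylamino-4β-hydroxy-5β-isobutyryloxy-9-oxo-10αH,11βH-germacran-12,6α-olide
Product: 30 8α-angeloyloxy-4β-hydroxy-5β-isobutyryloxy-9-oxo-10αH-germacr-11(13)-en-12,6α-olide (target), via methiodide 29 (not isolated)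
Conditions: MeI, THF, rt; then NaHCO3 (aq), rt
Reagents that add atoms: none
Why: N-Methylation followed by bicarbonate-induced E1cB (Hofmann-type) loss of trimethylamine from the β-ammonio lactone is the standard way to regenerate an α-methylene lactone from its amine adduct and is mild enough for both esters, the tertiary alcohol and the epimerisable C8 and C10 centres.

Compound list
1 | (2E,6E)-farnesol | CC(C)=CCC/C(C)=C/CC/C(C)=C/CO | starting material
2 | (2E,6E)-farnesyl methanesulfonate (not isolated) | CC(C)=CCC/C(C)=C/CC/C(C)=C/COS(C)(=O)=O | intermediate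
3 | (2E,6E)-farnesyl chloride | CC(C)=CCC/C(C)=C/CC/C(C)=C/CCl | intermediate
4 | (2E,6E)-farnesyl diphosphate (drawn as free acid, handled as ammonium salt) | CC(C)=CCC/C(C)=C/CC/C(C)=C/COP(=O)(O)OP(=O)(O)O | intermediate
5 | (7R)-germacra-1(10)E,4E-dien-11-yl cation (enzyme-bound, not isolated) | C[C+](C)[C@@H]1CC/C(C)=C/CC/C(C)=C/C1 | intermediate
6 | (+)-(R)-germacrene A, (7R)-germacra-1(10)E,4E,11-triene | CC(=C)[C@@H]1CC/C(C)=C/CC/C(C)=C/C1 | intermediate
7 | (7R)-germacra-1(10)E,4E,11(13)-trien-12-ol (not isolated) | C=C(CO)[C@@H]1CC/C(C)=C/CC/C(C)=C/C1 | intermediate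
8 | (7R)-germacra-1(10)E,4E,11(13)-trien-12-al (not isolated) | C=C(C=O)[C@@H]1CC/C(C)=C/CC/C(C)=C/C1 | intermediate
9 | germacrene A acid, (7R)-germacra-1(10)E,4E,11(13)-trien-12-oic acid (not isolated) | C=C(C(=O)O)[C@@H]1CC/C(C)=C/CC/C(C)=C/C1 | intermediate
10 | 6α-hydroxygermacra-1(10)E,4E,11(13)-trien-12-oic acid (not isolated) | C=C(C(=O)O)[C@@H]1CC/C(C)=C/CC/C(C)=C/[C@H]1O | intermediate
11 | (+)-costunolide, germacra-1(10)E,4E,11(13)-trien-12,6α-olide | C1C/C(C)=C/CC/C(C)=C/[C@H]2OC(=O)C(=C)[C@H]12 | intermediate
12 | (–)-parthenolide, 4α,5β-epoxygermacra-1(10)E,11(13)-dien-12,6α-olide | C=C1C(=O)O[C@H]2[C@H]1CC/C(C)=C/CC[C@@]3(C)O[C@H]23 | intermediate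
13 | 9β-hydroxyparthenolide | C=C1C(=O)O[C@H]2[C@H]1C[C@H](O)/C(C)=C/CC[C@@]3(C)O[C@H]23 | intermediate
14 | 9-oxoparthenolide (1(10)E-en-9-one) | C=C1C(=O)O[C@H]2[C@H]1CC(=O)/C(C)=C/CC[C@@]3(C)O[C@H]23 | intermediate
15 | lithium C8=C9 dienolate of 14, C7 and C10 cis (not isolated) | C=C1C(=O)O[C@H]2[C@H]1/C=C(/O[Li])\C(C)=C\CC[C@@]3(C)O[C@H]23 | intermediate
16 | 9-(trimethylsilyloxy)-8,9-didehydroparthenolide, C7 and C10 cis on C8=C9 | C=C1C(=O)O[C@H]2[C@H]1/C=C(/O[Si](C)(C)C)\C(C)=C\CC[C@@]3(C)O[C@H]23 | intermediate
17 | 8α,9α-epoxy-9β-(trimethylsilyloxy)parthenolide (not isolated) | C=C1C(=O)O[C@H]2[C@H]1[C@H]3O[C@@]3(O[Si](C)(C)C)/C(C)=C/CC[C@@]4(C)O[C@H]24 | intermediate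
18 | 8α-(trimethylsilyloxy)-9-oxoparthenolide (not isolated) | C=C1C(=O)O[C@H]2[C@H]1[C@@H](O[Si](C)(C)C)C(=O)/C(C)=C/CC[C@@]3(C)O[C@H]23 | intermediate
19 | 8α-hydroxy-9-oxoparthenolide | C=C1C(=O)O[C@H]2[C@H]1[C@@H](O)C(=O)/C(C)=C/CC[C@@]3(C)O[C@H]23 | intermediate
20 | angelic acid, (Z)-2-methylbut-2-enoic acid | C/C=C(/C)C(=O)O | starting material
21 | angelic 2,4,6-trichlorobenzoic anhydride (not isolated) | C/C=C(/C)C(=O)OC(=O)c1c(Cl)cc(Cl)cc1Cl | intermediate
22 | 8α-angeloyloxy-9-oxoparthenolide | C=C1C(=O)O[C@H]2[C@H]1[C@@H](OC(=O)/C(C)=C\C)C(=O)/C(C)=C/CC[C@@]3(C)O[C@H]23 | intermediate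
23 | 13-dimethylamino-11βH-11,13-dihydro-8α-angeloyloxy-9-oxoparthenolide | CN(C)C[C@@H]1C(=O)O[C@H]2[C@H]1[C@@H](OC(=O)/C(C)=C\C)C(=O)/C(C)=C/CC[C@@]3(C)O[C@H]23 | intermediate
24 | copper(I) C9=C10 enolate of 25, phosphine ligands omitted, drawn with C8 and C1 cis (not isolated) | CN(C)C[C@@H]1C(=O)O[C@H]2[C@H]1[C@@H](OC(=O)/C(C)=C\C)/C(O[Cu])=C(C)\CCC[C@@]3(C)O[C@H]23 | intermediate
25 | 8α-angeloyloxy-13-dimethylamino-4α,5β-epoxy-9-oxo-10αH,11βH-germacran-12,6α-olide | CN(C)C[C@@H]1C(=O)O[C@H]2[C@H]1[C@@H](OC(=O)/C(C)=C\C)C(=O)[C@H](C)CCC[C@@]3(C)O[C@H]23 | intermediate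
26 | 8α-angeloyloxy-13-dimethylamino-4β,5β-dihydroxy-9-oxo-10αH,11βH-germacran-12,6α-olide | CN(C)C[C@@H]1C(=O)O[C@H]2[C@H]1[C@@H](OC(=O)/C(C)=C\C)C(=O)[C@H](C)CCC[C@](C)(O)[C@@H]2O | intermediate
27 | isobutyryl chloride | CC(C)C(Cl)=O | starting material
28 | 8α-angeloyloxy-13-dimethylamino-4β-hydroxy-5β-isobutyryloxy-9-oxo-10αH,11βH-germacran-12,6α-olide | CN(C)C[C@@H]1C(=O)O[C@H]2[C@H]1[C@@H](OC(=O)/C(C)=C\C)C(=O)[C@H](C)CCC[C@](C)(O)[C@@H]2OC(=O)C(C)C | intermediate
29 | 13-trimethylammonio analogue of 28, iodide (not isolated) | C[N+](C)(C)C[C@@H]1C(=O)O[C@H]2[C@H]1[C@@H](OC(=O)/C(C)=C\C)C(=O)[C@H](C)CCC[C@](C)(O)[C@@H]2OC(=O)C(C)C.[I-] | intermediate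
30 | (4S,5R,6S,7S,8R,10R)-8α-angeloyloxy-4β-hydroxy-5β-isobutyryloxy-9-oxo-10αH-germacr-11(13)-en-12,6α-olide, CNP0141258.2 | C=C1C(=O)O[C@H]2[C@H]1[C@@H](OC(=O)/C(C)=C\C)C(=O)[C@H](C)CCC[C@](C)(O)[C@@H]2OC(=O)C(C)C | target

Total step count: 15. Longest linear sequence: 15 steps (1 to 30); 20 and 27 enter as purchased building blocks.

Steps most likely to fail

1. Step 13, epoxide hydrolysis. The tertiary C4–O bond may ionise ahead of the attack of water. Water could then return on the face the oxygen left (retention at C4), or a C15 proton could be lost to give the exocyclic allylic alcohol. The new C5 hydroxyl may also add to the C9 ketone as a hemiketal and disturb the acylation. The fallback sets out from 25 and makes the elimination the route. Cp2TiCl (Cp2TiCl2, Mn, THF, rt) should open the epoxide homolytically at C4 and, after capture by a second Ti(III) and β-hydride loss, give the 4(15)-en-5β-ol F1. Isobutyryl chloride 27 with pyridine should give its 5β-isobutyrate F2. Mukaiyama hydration (Co(acac)2, PhSiH3, O2, iPrOH, rt) should then form the tertiary C4–O bond by capture of the C4 radical anti to the C5 acyloxy group. This comes back to the route at 28 and bypasses 26.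

2. Step 9, Rubottom oxidation. The peracid may attack the enol ether with poor facial selectivity, or the silyl group may be lost before oxidation and return 14. The fallback sets out from 16 and uses the other epimer instead of discarding it. The 8β-hydroxy-9-oxoparthenolide F3 should be esterified with inversion in a Mitsunobu reaction with angelic acid 20 (PPh3, DIAD, PhMe, 0 °C to rt). This is an SN2 displacement at the carbon next to the ketone in which the acid acts only as the nucleophile and is never activated towards isomerisation. It comes back at 22 and bypasses 19.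

3. Step 12, conjugate reduction. The copper enolate may be protonated at C10 from the inner face, or the ketone may enolise afterwards, either of which gives the C10 epimer; the angelate may also be reduced in competition. The fallback sets out from 19 and sets C10 by hydrogen delivery before the angelate is present. Dimethylamine should give the amine adduct F4. H2 over Pd/C in EtOAc should add syn to the exposed outer face of the trans ring olefin and give the saturated 10αH hydroxy ketone F5. Yamaguchi acylation with the mixed anhydride 21 (from 20) comes back at 25 and bypasses 22 and 23.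

Further compounds
F1 | step 13 | 8α-angeloyloxy-13-dimethylamino-5β-hydroxy-9-oxo-10αH,11βH-germacr-4(15)-en-12,6α-olide | CN(C)C[C@@H]1C(=O)O[C@H]2[C@H]1[C@@H](OC(=O)/C(C)=C\C)C(=O)[C@H](C)CCCC(=C)[C@@H]2O
F2 | step 13 | 8α-angeloyloxy-13-dimethylamino-5β-isobutyryloxy-9-oxo-10αH,11βH-germacr-4(15)-en-12,6α-olide | CN(C)C[C@@H]1C(=O)O[C@H]2[C@H]1[C@@H](OC(=O)/C(C)=C\C)C(=O)[C@H](C)CCCC(=C)[C@@H]2OC(=O)C(C)C
F3 | step 9 | 8β-hydroxy-9-oxoparthenolide | C=C1C(=O)O[C@H]2[C@H]1[C@H](O)C(=O)/C(C)=C/CC[C@@]3(C)O[C@H]23
F4 | step 12 | 13-dimethylamino-11βH-11,13-dihydro-8α-hydroxy-9-oxoparthenolide | CN(C)C[C@@H]1C(=O)O[C@H]2[C@H]1[C@@H](O)C(=O)/C(C)=C/CC[C@@]3(C)O[C@H]23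
F5 | step 12 | 13-dimethylamino-4α,5β-epoxy-8α-hydroxy-9-oxo-10αH,11βH-germacran-12,6α-olide | CN(C)C[C@@H]1C(=O)O[C@H]2[C@H]1[C@@H](O)C(=O)[C@H](C)CCC[C@@]3(C)O[C@H]23
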